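**Plan**
- The last disconnection is the C(sp3)–C(sp2) bond between the ethylene linker and diene carbon C1 of ring B (B-alkyl Suzuki coupling). It gives a decalin dienyl triflate and a vinyl-substituted perhydrobenzoxepinone.
- In the decalin, the C8a–C8 and C4a–C5 bonds of ring A are cut (quinone Diels–Alder). Ring B has methyl groups on C2 and C8a, the two carbons flanking C1, which is the substitution pattern of 2,6-dimethylbenzoquinone. Ring A has its carbinol carbon C6 next to the CMe2 carbon C5, which is a 2-silyloxy diene with a dimethylated terminus.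
- In the left bicycle, the O1–C2 ether bond and the C5a–C6 bond are cut (diepoxide cascade ended by an allylsilane). The chain comes from geranyl bromide and methyl acetoacetate.
- Forward: ring A is annulated onto the quinone (ring B), the fusion is epimerised to trans, C4 is deoxygenated and C1 becomes the dienyl triflate. In the left half the oxepane and then the cyclohexane close in one cascade. The two halves are joined last.
- Stereochemistry, right half: C8a from the chiral Lewis acid in the cycloaddition, C4a by epimerisation, C6 by substrate-controlled hydride reduction.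
- Stereochemistry, left half: C9a and C5a from Shi epoxidation, C6 from the chair transition state of the cascade, C7 by hydrogenation anti to the angular methyl.

Key step: step 2

Assumption: the sense of induction of the oxazaborolidinium salt with this hindered diene cannot be assigned with certainty; the (R)-catalyst is written, and its (S)-enantiomer would be used if it favoured the mirror-image adduct.

Locants: the right half is numbered as a naphthalene (C1 linker carbon, C2 methyl-bearing, C4a/C8a ring fusion, C5 CMe2, C6 carbinol). The left half is numbered as a 1-benzoxepine (O1, C2 CMe2, C3 carbonyl, C5a angular carbon, C6 side-chain carbon, C7 methyl-bearing, C9a O-bearing).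

**Right half**

Step 1
Reactants: 1 4-methylpent-1-en-3-one
Product: 2 4-methyl-3-(triisopropylsilyloxy)penta-1,3-diene
Conditions: i-Pr3SiOTf, Et3N, CH2Cl2, 0 → 23 °C
Reagents that add atoms: triisopropylsilyl trifluoromethanesulfonate, CC(C)[Si](C(C)C)(C(C)C)OS(=O)(=O)C(F)(F)F
Why: Soft enolisation and O-silylation (silyl enol ether formation) can only involve the isopropyl methine, the sole α-hydrogen, so the tetrasubstituted silyl dienol ether should form regiospecifically.

Step 2
Reactants: 3 2,6-dimethyl-1,4-benzoquinone; 2 4-methyl-3-(triisopropylsilyloxy)penta-1,3-diene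
Product: 4 (4aR,8aS)-2,5,5,8a-tetramethyl-6-(triisopropylsilyloxy)-4a,5,8,8a-tetrahydronaphthalene-1,4-dione (cis-fused adduct)
Conditions: (R)-3,3-diphenyl-1-(2-methylphenyl)tetrahydro-1H,3H-pyrrolo[1,2-c][1,3,2]oxazaborole·HN(SO2CF3)2 (20 mol %), CH2Cl2, −78 → −20 °C
Reagents that add atoms: none
Why: The cationic boron should bind the less hindered, more basic C4 carbonyl of 3 (flanked by two vinylic C–H) and lower the LUMO of the C2=C3 bond, making this a Lewis-acid-catalysed (4+2) cycloaddition of the type known for quinones and 2-silyloxy-1,3-dienes under chiral oxazaborolidinium catalysis. The unhindered CH2 terminus of 2 bonds to the methyl-bearing β-carbon C2 and the CMe2 terminus to C3–H, either in one asynchronous step or through a boron enolate/silyloxyallyl cation pair that collapses at once; in both cases ring A closes as a six-membered ring in the (4+2) sense (6-endo with respect to the allyl cation in the stepwise limit). Both new stereocentres form suprafacially on the quinone, so the angular methyl at C8a and the hydrogen at C4a are cis, and their absolute configuration is set by the catalyst, whose aryl group covers one face of the bound enedione so that the diene adds to the other. The step needs regioselectivity, which the substrate secures because the other orientation would join the CMe2 carbon to the methyl-bearing C2 (two fully substituted carbons), and π-facial selectivity, which is the catalyst's task alone because the two methyl-bearing double bonds are equivalent by symmetry. The angular methyl keeps the adduct from aromatising, and the bulky triisopropylsilyl group disfavours loss of silicon before ring closure.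

Step 3
Reactants: 4 cis-fused adduct
Product: 6 (4aS,8aS)-2,5,5,8a-tetramethyl-4a,7,8,8a-tetrahydronaphthalene-1,4,6(5H)-trione (trans-fused triketone), via cis-fused triketone 5 (not isolated)
Conditions: 48% aq. HF, MeCN, 0 °C; then Et3N (excess), 23 °C
Reagents that add atoms: none
Why: Protodesilylation of the silyl enol ether frees the ring A ketone, and amine-mediated enolisation of the C4a–H next to the C4 carbonyl followed by reprotonation anti to the axial angular methyl should give the trans-decalin (base epimerisation of a quinone Diels–Alder adduct).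

Step 4
Reactants: 6 trans-fused triketone
Product: 7 (4R,4aS,6S,8aS)-4,6-dihydroxy-2,5,5,8a-tetramethyl-4a,5,6,7,8,8a-hexahydronaphthalen-1(4H)-one
Conditions: NaBH4, CeCl3·7H2O, MeOH/CH2Cl2, −78 → −40 °C
Reagents that add atoms: none
Why: Luche reduction should reduce the C4 carbonyl 1,2 and spare the C1 carbonyl, which is shielded by the quaternary C8a and the C2 methyl; axial hydride attack on the ring A ketone anti to the two axial methyls gives the equatorial 6-alcohol, cis to the angular methyl, as with 4,4-dimethyl-3-keto terpenoids. The C4 configuration is of no consequence.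

Step 5
Reactants: 7 dihydroxy enone
Product: 8 (4aS,6S,8aS)-6-hydroxy-2,5,5,8a-tetramethyl-4a,5,6,7,8,8a-hexahydronaphthalen-1(4H)-one
Conditions: Zn dust, AcOH, 90 °C
Reagents that add atoms: none
Why: Reduction of a vinylogous α-ketol: two-electron transfer from zinc to the enone expels the axial γ-hydroxyl at C4, which is aligned with the π-system, and protonation of the zinc dienolate under the hot acidic conditions should give the conjugated enone; the isolated C6 alcohol is inert.

Step 6
Reactants: 8 hydroxy enone
Product: 9 (4aS,6S,8aS)-2,5,5,8a-tetramethyl-6-(triethylsilyloxy)-4a,5,6,7,8,8a-hexahydronaphthalen-1(4H)-one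
Conditions: Et3SiCl, imidazole, DMAP (cat.), DMF, 23 °C
Reagents that add atoms: chlorotriethylsilane, CC[Si](Cl)(CC)CC
Why: Silylation of the equatorial secondary alcohol; the triethylsilyl ether should survive KN(SiMe3)2 and aqueous carbonate and is removed by fluoride at the end.

Step 7
Reactants: 9 silyl ether enone
Product: 10 (4aS,6S,8aS)-2,5,5,8a-tetramethyl-6-(triethylsilyloxy)-4a,5,6,7,8,8a-hexahydronaphthalen-1-yl trifluoromethanesulfonate
Conditions: KN(SiMe3)2, THF, −78 °C; PhNTf2, −78 → 0 °C
Reagents that add atoms: N-phenylbis(trifluoromethanesulfonimide), O=S(=O)(N(c1ccccc1)S(=O)(=O)C(F)(F)F)C(F)(F)F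
Why: C8a is quaternary, so the enone has no α′-hydrogen and the base can only remove a γ-hydrogen at C4; O-sulfonylation of the linear dienolate should give the 1,3-dienyl triflate (enol triflate formation) without touching C4a.

**Left half**

Step 8
Reactants: 11 methyl acetoacetate; 12 geranyl bromide
Product: 13 methyl (6E)-7,11-dimethyl-3-oxododeca-6,10-dienoate
Conditions: NaH, THF, 0 °C; n-BuLi, 0 °C; then 12, 0 → 23 °C
Reagents that add atoms: none
Why: The γ-carbon of the acetoacetate dianion displaces the primary allylic bromide (SN2 alkylation of a β-keto ester dianion) with retention of the E-alkene.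

Step 9
Reactants: 13 β-keto ester
Product: 14 methyl (2Z,6E)-3-(diethoxyphosphoryloxy)-7,11-dimethyldodeca-2,6,10-trienoate
Conditions: NaH, Et2O, 0 °C; ClP(O)(OEt)2, 0 → 23 °C
Reagents that add atoms: diethyl chlorophosphate, CCOP(=O)(Cl)OCC
Why: O-Phosphorylation of the chelated sodium enolate should give the (Z)-enol phosphate (enol phosphate formation).

Step 10
Reactants: 14 enol phosphate
Product: 15 methyl (2Z,6E)-7,11-dimethyl-3-[(trimethylsilyl)methyl]dodeca-2,6,10-trienoate
Conditions: Me3SiCH2MgCl, Ni(acac)2 (5 mol %), THF, 0 → 23 °C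
Reagents that add atoms: (trimethylsilyl)methylmagnesium chloride, C[Si](C)(C)C[Mg]Cl
Why: Nickel-catalysed Kumada-type coupling of the enol phosphate proceeds with retention of alkene geometry and should give the (Z)-allylsilane, in which the ester is cis to the CH2SiMe3 group.

Step 11
Reactants: 15 allylsilane triene
Product: 16 methyl (2Z)-5-[(2S,3S)-3-{2-[(2S)-3,3-dimethyloxiran-2-yl]ethyl}-3-methyloxiran-2-yl]-3-[(trimethylsilyl)methyl]pent-2-enoate
Conditions: 1,2:4,5-di-O-isopropylidene-β-L-erythro-2,3-hexodiulo-2,6-pyranose (enantiomer of the fructose-derived Shi ketone, 0.6 equiv), Oxone (2KHSO5·KHSO4·K2SO4), K2CO3, Bu4NHSO4, MeCN/CH2(OMe)2/aq. Na2B4O7 buffer (pH 10.5), 0 °C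
Reagents that add atoms: potassium peroxymonosulfate, [K+].[O-]S(=O)(=O)OO
Why: Shi epoxidation: the chiral dioxirane oxidises the two electron-rich trisubstituted alkenes through a spiro transition state and leaves the electron-poor enoate alone; reagent control sets all three epoxide stereocentres in the S series.

Step 12
Reactants: 16 diepoxide
Product: 18 methyl (3S,5aS,6R,9aS)-3-hydroxy-2,2,5a-trimethyl-7-methylidenedecahydro-1-benzoxepine-6-carboxylate, via O-trimethylsilyl ether 17 (not isolated)
Conditions: Me3SiOTf, 2,6-di-tert-butyl-4-methylpyridine, CH2Cl2, −78 °C; then MeOH, K2CO3, 0 °C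
Reagents that add atoms: none
Why: Tandem oxa-/carbacyclisation of a 1,5-diepoxide: the silylated terminal epoxide is opened at its tertiary carbon by the oxygen of the internal epoxide, and the resulting bicyclic epoxonium ion is opened at its tertiary carbon, with inversion, by the γ-carbon of the allylsilane through a chair transition state; this should give the trans-fused oxepane, the equatorial ester (from the Z-allylsilane) and, after loss of silicon, the exocyclic methylene; methanolysis frees the C3 alcohol.

Step 13
Reactants: 18 methylene ester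
Product: 19 methyl (3S,5aS,6R,7R,9aS)-3-hydroxy-2,2,5a,7-tetramethyldecahydro-1-benzoxepine-6-carboxylate
Conditions: H2 (1 atm), PtO2, EtOAc, 23 °C
Reagents that add atoms: none
Why: Heterogeneous hydrogenation should occur on the face away from the axial angular methyl, which is 1,3-related to the methylene carbon, leaving the new C7 methyl axial and cis to both the angular methyl and the ester.

Step 14
Reactants: 19 hydroxy ester
Product: 20 (3S,5aS,6R,7R,9aS)-6-(hydroxymethyl)-2,2,5a,7-tetramethyldecahydro-1-benzoxepin-3-ol
Conditions: LiAlH4, THF, 0 → 23 °C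
Reagents that add atoms: none
Why: Hydride reduction of the ester to the primary alcohol; no stereocentre is affected.

Step 15
Reactants: 20 diol
Product: 21 (5aS,6R,7R,9aS)-2,2,5a,7-tetramethyl-3-oxodecahydro-1-benzoxepine-6-carbaldehyde
Conditions: Dess–Martin periodinane, NaHCO3, CH2Cl2, 23 °C
Reagents that add atoms: none
Why: Dess–Martin oxidation converts both alcohols under buffered, non-enolising conditions, so the aldehyde α-carbon C6 should keep its configuration.

Step 16
Reactants: 21 keto aldehyde
Product: 22 (5aS,6R,7R,9aS)-6-ethenyl-2,2,5a,7-tetramethyloctahydro-1-benzoxepin-3(2H)-one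
Conditions: Ph3PCH3Br, KN(SiMe3)2, THF, 0 °C; then 21, −78 → 0 °C
Reagents that add atoms: methyltriphenylphosphonium bromide, C[P+](c1ccccc1)(c1ccccc1)c1ccccc1.[Br-]
Why: Wittig methylenation should take the aldehyde far faster than the ketone flanked by the O-substituted quaternary carbon; low temperature and only a slight excess of ylide guard against epimerisation at C6.

**Union and end game**

Step 17
Reactants: 22 vinyl ketone; 10 dienyl triflate
Product: 24 (5aS,6R,7R,9aS)-2,2,5a,7-tetramethyl-6-{2-[(4aR,6S,8aS)-2,5,5,8a-tetramethyl-6-(triethylsilyloxy)-4a,5,6,7,8,8a-hexahydronaphthalen-1-yl]ethyl}octahydro-1-benzoxepin-3(2H)-one, via B-alkyl-9-BBN adduct 23 (not isolated)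
Conditions: 9-BBN dimer, THF, 23 °C; then 10, Pd(dppf)Cl2 (10 mol %; dppf = 1,1′-bis(diphenylphosphino)ferrocene), AsPh3, Cs2CO3, DMF/H2O, 23 → 50 °C
Reagents that add atoms: none
Why: Anti-Markovnikov hydroboration of the monosubstituted alkene should outpace reduction of the hindered ketone, and B-alkyl Suzuki–Miyaura coupling with the dienyl triflate forms the linker–C1 bond with the diene intact; no stereocentre is created.

Step 18
Reactants: 24 coupled silyl ether
Product: 25 (5aS,6R,7R,9aS)-6-{2-[(4aR,6S,8aS)-6-hydroxy-2,5,5,8a-tetramethyl-4a,5,6,7,8,8a-hexahydronaphthalen-1-yl]ethyl}-2,2,5a,7-tetramethyloctahydro-1-benzoxepin-3(2H)-one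
Conditions: HF·pyridine, THF/pyridine, 0 → 23 °C
Reagents that add atoms: none
Why: Fluoride-mediated cleavage of the triethylsilyl ether (desilylation) under buffered conditions that should leave the diene and the ketone untouched.

**Compound list**

1 | 4-methylpent-1-en-3-one | CC(C)C(=O)C=C | starting material
2 | 4-methyl-3-(triisopropylsilyloxy)penta-1,3-diene | C=CC(O[Si](C(C)C)(C(C)C)C(C)C)=C(C)C | intermediate
3 | 2,6-dimethyl-1,4-benzoquinone | CC1=CC(=O)C=C(C)C1=O | starting material
4 | cis-fused adduct, (4aR,8aS)-2,5,5,8a-tetramethyl-6-(triisopropylsilyloxy)-4a,5,8,8a-tetrahydronaphthalene-1,4-dione | O=C1C(C)=CC(=O)[C@@H]2C(C)(C)C(O[Si](C(C)C)(C(C)C)C(C)C)=CC[C@]12C | intermediate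
5 | cis-fused triketone, (4aR,8aS)-2,5,5,8a-tetramethyl-4a,7,8,8a-tetrahydronaphthalene-1,4,6(5H)-trione | O=C1C(C)=CC(=O)[C@@H]2C(C)(C)C(=O)CC[C@]12C | intermediate (not isolated)
6 | trans-fused triketone, (4aS,8aS)-2,5,5,8a-tetramethyl-4a,7,8,8a-tetrahydronaphthalene-1,4,6(5H)-trione | O=C1C(C)=CC(=O)[C@H]2C(C)(C)C(=O)CC[C@]12C | intermediate
7 | (4R,4aS,6S,8aS)-4,6-dihydroxy-2,5,5,8a-tetramethyl-4a,5,6,7,8,8a-hexahydronaphthalen-1(4H)-one | O=C1C(C)=C[C@@H](O)[C@H]2C(C)(C)[C@@H](O)CC[C@]12C | intermediate
8 | (4aS,6S,8aS)-6-hydroxy-2,5,5,8a-tetramethyl-4a,5,6,7,8,8a-hexahydronaphthalen-1(4H)-one | O=C1C(C)=CC[C@H]2C(C)(C)[C@@H](O)CC[C@]12C | intermediate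
9 | (4aS,6S,8aS)-2,5,5,8a-tetramethyl-6-(triethylsilyloxy)-4a,5,6,7,8,8a-hexahydronaphthalen-1(4H)-one | O=C1C(C)=CC[C@H]2C(C)(C)[C@@H](O[Si](CC)(CC)CC)CC[C@]12C | intermediate
10 | (4aS,6S,8aS)-2,5,5,8a-tetramethyl-6-(triethylsilyloxy)-4a,5,6,7,8,8a-hexahydronaphthalen-1-yl trifluoromethanesulfonate | O=S(=O)(OC1=C(C)C=C[C@H]2C(C)(C)[C@@H](O[Si](CC)(CC)CC)CC[C@]12C)C(F)(F)F | intermediate
11 | methyl acetoacetate | COC(=O)CC(C)=O | starting material
12 | geranyl bromide | BrC/C=C(\C)CCC=C(C)C | starting material
13 | methyl (6E)-7,11-dimethyl-3-oxododeca-6,10-dienoate | COC(=O)CC(=O)CC/C=C(\C)CCC=C(C)C | intermediate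
14 | methyl (2Z,6E)-3-(diethoxyphosphoryloxy)-7,11-dimethyldodeca-2,6,10-trienoate | COC(=O)/C=C(\OP(=O)(OCC)OCC)CC/C=C(\C)CCC=C(C)C | intermediate
15 | methyl (2Z,6E)-7,11-dimethyl-3-[(trimethylsilyl)methyl]dodeca-2,6,10-trienoate | COC(=O)/C=C(\C[Si](C)(C)C)CC/C=C(\C)CCC=C(C)C | intermediate
16 | (6S,7S,10S)-diepoxide of 15 | COC(=O)/C=C(\C[Si](C)(C)C)CC[C@@H]1O[C@@]1(C)CC[C@@H]1OC1(C)C | intermediate
17 | O-trimethylsilyl ether of 18 | COC(=O)[C@@H]2C(=C)CC[C@@H]3OC(C)(C)[C@@H](O[Si](C)(C)C)CC[C@]32C | intermediate (not isolated)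
18 | methyl (3S,5aS,6R,9aS)-3-hydroxy-2,2,5a-trimethyl-7-methylidenedecahydro-1-benzoxepine-6-carboxylate | COC(=O)[C@@H]2C(=C)CC[C@@H]3OC(C)(C)[C@@H](O)CC[C@]32C | intermediate
19 | methyl (3S,5aS,6R,7R,9aS)-3-hydroxy-2,2,5a,7-tetramethyldecahydro-1-benzoxepine-6-carboxylate | COC(=O)[C@@H]2[C@H](C)CC[C@@H]3OC(C)(C)[C@@H](O)CC[C@]32C | intermediate
20 | (3S,5aS,6R,7R,9aS)-6-(hydroxymethyl)-2,2,5a,7-tetramethyldecahydro-1-benzoxepin-3-ol | OC[C@@H]2[C@H](C)CC[C@@H]3OC(C)(C)[C@@H](O)CC[C@]32C | intermediate
21 | (5aS,6R,7R,9aS)-2,2,5a,7-tetramethyl-3-oxodecahydro-1-benzoxepine-6-carbaldehyde | O=C[C@@H]2[C@H](C)CC[C@@H]3OC(C)(C)C(=O)CC[C@]32C | intermediate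
22 | (5aS,6R,7R,9aS)-6-ethenyl-2,2,5a,7-tetramethyloctahydro-1-benzoxepin-3(2H)-one | C=C[C@@H]2[C@H](C)CC[C@@H]3OC(C)(C)C(=O)CC[C@]32C | intermediate
23 | B-alkyl-9-BBN adduct of 22 | C(C[C@@H]2[C@H](C)CC[C@@H]3OC(C)(C)C(=O)CC[C@]32C)B4C5CCCC4CCC5 | intermediate (not isolated)
24 | triethylsilyl ether of the target | CC1=C(CC[C@@H]2[C@H](C)CC[C@@H]3OC(C)(C)C(=O)CC[C@]32C)[C@@]2(C)CC[C@H](O[Si](CC)(CC)CC)C(C)(C)[C@@H]2C=C1 | intermediate
25 | CNP0106412.1 | CC1=C(CC[C@@H]2[C@H](C)CC[C@@H]3OC(C)(C)C(=O)CC[C@]32C)[C@@]2(C)CC[C@H](O)C(C)(C)[C@@H]2C=C1 | target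

**Totals and risks**

Total steps: 18. Longest linear sequence: 11 (steps 8–18).

Steps most likely to fail:

1. Step 2. The congested CMe2 terminus may slow bond formation to C3 so much that the catalyst-bound pathway no longer dominates: conversion stalls, the open zwitterion loses silicon and tautomerises to a hydroquinone, or facial selectivity is low.
 Fallback: absolute configuration is taken from a resolution instead of the catalyst. Setting out from 2 and 3, the cycloaddition is run thermally without Lewis acid (toluene, 110 °C), where the innate polarisation of 3 and the steric demand of the diene favour the same orientation. This gives 4 together with its mirror image, the racemic cis adduct F1. Steps 3–5 are applied unchanged to the racemate and give, beside 5–8, the mirror-image cis-fused triketone F2 (not isolated), the mirror-image trans-fused triketone F3, the mirror-image diol F4 and the mirror-image hydroxy enone F5. The racemic alcohol is esterified with (S)-2-methoxy-2-phenylacetic acid (DCC, DMAP, CH2Cl2) to the (S)-O-methylmandelate of 8 F6 and the (S)-O-methylmandelate of the mirror-image alcohol F7, which are separated by chromatography or crystallisation. Saponification of F6 (LiOH, THF/MeOH/H2O) comes back to the route at 8.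

2. Step 12. The allylsilane is conjugated to an ester and is a weak nucleophile. The epoxonium ion may be captured too slowly and collapse by hydride shift or triflate opening, or the internal epoxide may be opened first so that the resulting hydroxy epoxide closes 6-exo to a tetrahydropyran.
 Fallback: the cascade is terminated by a silyl enol ether, the nucleophile class best documented for such diepoxide cascades, and the methylene group is added afterwards by olefination. Setting out from 13, t-BuMe2SiOTf/Et3N gives the (Z)-silyl enol ether F8. Shi epoxidation as in step 11 gives the silyl enol ether diepoxide F9. Me3SiOTf/2,6-di-tert-butyl-4-methylpyridine at −78 °C gives the bicyclic β-keto ester O-trimethylsilyl ether F10, which is methanolysed (K2CO3, MeOH) to the hydroxy β-keto ester F11. Wittig methylenation of the ring ketone (Ph3P=CH2 in excess, toluene, 60 °C) comes back to the route at 18.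

3. Step 17. 9-BBN may reduce the oxepanone in competition with hydroboration of the hindered vinyl group, so that borane is consumed and a ketone/alcohol mixture enters a coupling that is already slow at the hindered dienyl triflate.
 Fallback: the oxepane carbonyl is introduced only after the two halves are joined. Setting out from 20, selective oxidation of the primary alcohol (TEMPO cat., PhI(OAc)2, CH2Cl2) gives the hydroxy aldehyde F12, and Wittig methylenation gives the vinyl alcohol F13. Hydroboration with excess 9-BBN gives the B-alkyl-9-BBN adduct O-borinate F14 (not isolated), which is coupled with 10 under the conditions of step 17 to the coupled alcohol F15. Dess–Martin oxidation comes back to the route at 24.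

**Further compounds**

F1 | step 2 | mirror image of 4, formed with 4 as the racemic cis adduct | O=C1C(C)=CC(=O)[C@H]2C(C)(C)C(O[Si](C(C)C)(C(C)C)C(C)C)=CC[C@@]12C
F2 | step 2 | mirror image of cis-fused triketone 5 (not isolated) | O=C1C(C)=CC(=O)[C@H]2C(C)(C)C(=O)CC[C@@]12C
F3 | step 2 | mirror image of trans-fused triketone 6 | O=C1C(C)=CC(=O)[C@@H]2C(C)(C)C(=O)CC[C@@]12C
F4 | step 2 | mirror image of diol 7 | O=C1C(C)=C[C@H](O)[C@@H]2C(C)(C)[C@H](O)CC[C@@]12C
F5 | step 2 | mirror image of hydroxy enone 8 | O=C1C(C)=CC[C@@H]2C(C)(C)[C@H](O)CC[C@@]12C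
F6 | step 2 | (S)-O-methylmandelate of 8 | O=C1C(C)=CC[C@H]2C(C)(C)[C@@H](OC(=O)[C@@H](OC)c3ccccc3)CC[C@]12C
F7 | step 2 | (S)-O-methylmandelate of F5 | O=C1C(C)=CC[C@@H]2C(C)(C)[C@H](OC(=O)[C@@H](OC)c3ccccc3)CC[C@@]12C
F8 | step 12 | methyl (2Z,6E)-3-(tert-butyldimethylsilyloxy)-7,11-dimethyldodeca-2,6,10-trienoate | COC(=O)/C=C(\O[Si](C)(C)C(C)(C)C)CC/C=C(\C)CCC=C(C)C
F9 | step 12 | (6S,7S,10S)-diepoxide of F8 | COC(=O)/C=C(\O[Si](C)(C)C(C)(C)C)CC[C@@H]1O[C@@]1(C)CC[C@@H]1OC1(C)C
F10 | step 12 | O-trimethylsilyl ether of F11 (not isolated) | COC(=O)[C@@H]2C(=O)CC[C@@H]3OC(C)(C)[C@@H](O[Si](C)(C)C)CC[C@]32C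
F11 | step 12 | methyl (3S,5aS,6S,9aS)-3-hydroxy-2,2,5a-trimethyl-7-oxodecahydro-1-benzoxepine-6-carboxylate | COC(=O)[C@@H]2C(=O)CC[C@@H]3OC(C)(C)[C@@H](O)CC[C@]32C
F12 | step 17 | (3S,5aS,6R,7R,9aS)-3-hydroxy-2,2,5a,7-tetramethyldecahydro-1-benzoxepine-6-carbaldehyde | O=C[C@@H]2[C@H](C)CC[C@@H]3OC(C)(C)[C@@H](O)CC[C@]32C
F13 | step 17 | (3S,5aS,6R,7R,9aS)-6-ethenyl-2,2,5a,7-tetramethyldecahydro-1-benzoxepin-3-ol | C=C[C@@H]2[C@H](C)CC[C@@H]3OC(C)(C)[C@@H](O)CC[C@]32C
F14 | step 17 | B-alkyl-9-BBN adduct of F13 as its O-borinate (not isolated) | C(C[C@@H]2[C@H](C)CC[C@@H]3OC(C)(C)[C@@H](OB6C7CCCC6CCC7)CC[C@]32C)B4C5CCCC4CCC5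
F15 | step 17 | coupled C3 alcohol, triethylsilyl ether at the decalin carbinol | CC1=C(CC[C@@H]2[C@H](C)CC[C@@H]3OC(C)(C)[C@@H](O)CC[C@]32C)[C@@]2(C)CC[C@H](O[Si](CC)(CC)CC)C(C)(C)[C@@H]2C=C1
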